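**Retrosynthetic overview**
1. Target 13 ⇒ 12 (loss of one MOM group) ⇒ 10. The three C5 units of 12 are taken back to O-bound ethers (7-O-prenyl, 3'-O-prenyl, 4'-O-dimethylpropargyl); one thermal step moves them to carbon and closes the dimethylpyran ring through its C–O bond.
2. 10 ⇒ chalcone 9 by cutting ring C at O1–C2 and C3–OH (oxidative oxa-cyclisation, the central C–O bond-forming step); 9 ⇒ ketone 4 + aldehyde 8.
3. 4 ⇒ 2,4,6-trihydroxyacetophenone 1 by two O-alkylations; 8 ⇒ 3,4-dihydroxybenzaldehyde 5 by two site-selective O-alkylations.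
4. Ring order: rings A and B are bought; ring C (pyranone) is formed in step 5; ring D (dimethylpyran) in step 6.

Assumption: the target SMILES holds no stereocentre and no stereogenic double bond, so the compound is achiral and no enantiocontrol is needed.

**Route**

Step 1
Reactants: 1 2,4,6-trihydroxyacetophenone; 2 1-bromo-3-methylbut-2-ene (prenyl bromide)
Product: 3 1-{2,6-dihydroxy-4-[(3-methylbut-2-en-1-yl)oxy]phenyl}ethan-1-one
Conditions: K2CO3 (1.0 equiv), acetone, 40 °C
Reagents that add atoms: none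
Why: Williamson etherification in which one equivalent of weak base ionises only the 4-OH, the most acidic hydroxyl and the only one not hydrogen-bonded to the acetyl group, so O-alkylation is para-selective in an aprotic medium; no stereocentre is formed.

Step 2
Reactants: 3 1-{2,6-dihydroxy-4-[(3-methylbut-2-en-1-yl)oxy]phenyl}ethan-1-one
Product: 4 1-{2-hydroxy-6-(methoxymethoxy)-4-[(3-methylbut-2-en-1-yl)oxy]phenyl}ethan-1-one
Conditions: MOMCl (1.1 equiv), K2CO3, acetone, 0 °C → rt
Reagents that add atoms: chloromethyl methyl ether (MOMCl), COCCl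
Why: Williamson-type acetal ether formation on a symmetric substrate, so either ortho-OH gives the same product, while the remaining OH is chelated to the ketone, resists a second alkylation and is kept as the future ring oxygen O1.

Step 3
Reactants: 5 3,4-dihydroxybenzaldehyde; 6 3-chloro-3-methylbut-1-yne
Product: 7 3-hydroxy-4-[(2-methylbut-3-yn-2-yl)oxy]benzaldehyde
Conditions: K2CO3 (1.05 equiv), KI (cat.), CuI (cat.), DMF, 60 °C, N2
Reagents that add atoms: none
Why: Copper-assisted propargylic etherification (Williamson type) in which the 4-OH, para to the formyl group and markedly more acidic than the 3-OH, is the only phenoxide present with one equivalent of base and takes the tertiary propargyl unit.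

Step 4
Reactants: 7 3-hydroxy-4-[(2-methylbut-3-yn-2-yl)oxy]benzaldehyde; 2 1-bromo-3-methylbut-2-ene (prenyl bromide)
Product: 8 3-[(3-methylbut-2-en-1-yl)oxy]-4-[(2-methylbut-3-yn-2-yl)oxy]benzaldehyde
Conditions: K2CO3, DMF, rt
Reagents that add atoms: none
Why: Williamson etherification of the one remaining phenol with a reactive allylic bromide, with no other site in 7 alkylated under K2CO3.

Step 5
Reactants: 4 1-{2-hydroxy-6-(methoxymethoxy)-4-[(3-methylbut-2-en-1-yl)oxy]phenyl}ethan-1-one; 8 3-[(3-methylbut-2-en-1-yl)oxy]-4-[(2-methylbut-3-yn-2-yl)oxy]benzaldehyde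
Product: 10 3-hydroxy-5-(methoxymethoxy)-7-[(3-methylbut-2-en-1-yl)oxy]-2-{3-[(3-methylbut-2-en-1-yl)oxy]-4-[(2-methylbut-3-yn-2-yl)oxy]phenyl}-4H-chromen-4-one, via chalcone 9 (not isolated)
Conditions: KOH (aq. 50%), EtOH, rt, 36 h; then MeOH, H2O2 (30%), 0 °C → rt
Reagents that add atoms: hydrogen peroxide, OO
Why: Claisen–Schmidt condensation gives the E-chalcone 9, and Algar–Flynn–Oyamada oxidation (hydroperoxide attack on the enone, 6-endo closure of the 2'-phenoxide at the benzylic carbon helped by the para-alkoxy group of ring B, then oxidation of the dihydroflavonol) forms the O1–C2 and C3–OH bonds of ring C; alkaline H2O2 leaves the isolated alkenes and the alkyne alone, and the E alkene and transient C2/C3 centres are erased on aromatisation.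

Step 6
Reactants: 10 3-hydroxy-5-(methoxymethoxy)-7-[(3-methylbut-2-en-1-yl)oxy]-2-{3-[(3-methylbut-2-en-1-yl)oxy]-4-[(2-methylbut-3-yn-2-yl)oxy]phenyl}-4H-chromen-4-one
Product: 12 3,7-dihydroxy-2-[8-hydroxy-2,2-dimethyl-5-(3-methylbut-2-en-1-yl)-2H-chromen-6-yl]-5-(methoxymethoxy)-8-(2-methylbut-3-en-2-yl)-4H-chromen-4-one, via pyranoflavonol diether 11 (not isolated)
Conditions: PhNEt2 (degassed), 150 °C, 2 h; then 205 °C, 3 h, Ar, sealed tube
Reagents that add atoms: none
Why: Proposed new method: a one-flask triple sigmatropic relay in which three O-bound C5 units move to carbon by three non-interfering pericyclic paths: (a) at 150 °C the 4'-O-dimethylpropargyl ether undergoes propargyl Claisen rearrangement to C5', the only free ortho position, then enolisation, [1,5]-H shift and oxa-6π electrocyclisation close the pyran C–O bond to give 11; (b) at 205 °C the 7-O-prenyl ether undergoes ortho-Claisen rearrangement to C8, favoured over C6 by the bond fixation of the benzopyranone and by the 5-OCH2OCH3 group crowding C6, and because the para position C4a is blocked the dienone can only enolise, which fixes the 1,1-dimethylallyl group; (c) the 3'-O-prenyl ether rearranges to C2', where the crowded dienone passes the unit on by Cope rearrangement to C6', the para position, and tautomerisation there gives the linear prenyl group and frees the 3'-OH, any 2'-(1,1-dimethylallyl)phenol formed by enolisation being able to re-enter through its dienone tautomer; the closest known reaction types are the thermal aryl dimethylpropargyl ether to 2,2-dimethylchromene rearrangement, the ortho-Claisen rearrangement of 7-prenyloxyflavones to 8-(1,1-dimethylallyl)flavones and the para-Claisen–Cope rearrangement of 2-prenyloxyacetophenones that carry an ortho hydrogen, which have not been run as one orthogonal cascade nor relayed to a carbon next to a flavonol C2–aryl bond; no stereocentre is formed.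

Step 7
Reactants: 12 3,7-dihydroxy-2-[8-hydroxy-2,2-dimethyl-5-(3-methylbut-2-en-1-yl)-2H-chromen-6-yl]-5-(methoxymethoxy)-8-(2-methylbut-3-en-2-yl)-4H-chromen-4-one
Product: 13 Broussoflavonol D, 3,5,7-trihydroxy-2-[8-hydroxy-2,2-dimethyl-5-(3-methylbut-2-en-1-yl)-2H-chromen-6-yl]-8-(2-methylbut-3-en-2-yl)-4H-chromen-4-one
Conditions: HCl (1 M), MeOH/THF, 25–40 °C
Reagents that add atoms: none
Why: Acid-catalysed acetal methanolysis of the 5-O-MOM group, which lies peri to the C4 carbonyl and is cleaved under conditions mild enough to spare the chromene, the prenyl group, the 1,1-dimethylallyl group next to the 7-OH and the free phenols.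

**Compound list**
1 | 2,4,6-trihydroxyacetophenone | CC(=O)c1c(O)cc(O)cc1O | starting material
2 | 1-bromo-3-methylbut-2-ene (prenyl bromide) | CC(C)=CCBr | starting material
3 | 1-{2,6-dihydroxy-4-[(3-methylbut-2-en-1-yl)oxy]phenyl}ethan-1-one | CC(=O)c1c(O)cc(OCC=C(C)C)cc1O | intermediate
4 | 1-{2-hydroxy-6-(methoxymethoxy)-4-[(3-methylbut-2-en-1-yl)oxy]phenyl}ethan-1-one | CC(=O)c1c(O)cc(OCC=C(C)C)cc1OCOC | intermediate
5 | 3,4-dihydroxybenzaldehyde | O=Cc1ccc(O)c(O)c1 | starting material
6 | 3-chloro-3-methylbut-1-yne | C#CC(C)(C)Cl | starting material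
7 | 3-hydroxy-4-[(2-methylbut-3-yn-2-yl)oxy]benzaldehyde | O=Cc1ccc(OC(C)(C)C#C)c(O)c1 | intermediate
8 | 3-[(3-methylbut-2-en-1-yl)oxy]-4-[(2-methylbut-3-yn-2-yl)oxy]benzaldehyde | O=Cc1ccc(OC(C)(C)C#C)c(OCC=C(C)C)c1 | intermediate
9 | (E)-1-{2-hydroxy-6-(methoxymethoxy)-4-[(3-methylbut-2-en-1-yl)oxy]phenyl}-3-{3-[(3-methylbut-2-en-1-yl)oxy]-4-[(2-methylbut-3-yn-2-yl)oxy]phenyl}prop-2-en-1-one (chalcone) | O=C(/C=C/c1ccc(OC(C)(C)C#C)c(OCC=C(C)C)c1)c1c(O)cc(OCC=C(C)C)cc1OCOC | intermediate
10 | 3-hydroxy-5-(methoxymethoxy)-7-[(3-methylbut-2-en-1-yl)oxy]-2-{3-[(3-methylbut-2-en-1-yl)oxy]-4-[(2-methylbut-3-yn-2-yl)oxy]phenyl}-4H-chromen-4-one | COCOc1cc(OCC=C(C)C)cc2oc(-c3ccc(OC(C)(C)C#C)c(OCC=C(C)C)c3)c(O)c(=O)c12 | intermediate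
11 | 2-{2,2-dimethyl-8-[(3-methylbut-2-en-1-yl)oxy]-2H-chromen-6-yl}-3-hydroxy-5-(methoxymethoxy)-7-[(3-methylbut-2-en-1-yl)oxy]-4H-chromen-4-one (pyranoflavonol diether) | COCOc1cc(OCC=C(C)C)cc2oc(-c3cc(OCC=C(C)C)c4OC(C)(C)C=Cc4c3)c(O)c(=O)c12 | intermediate
12 | 3,7-dihydroxy-2-[8-hydroxy-2,2-dimethyl-5-(3-methylbut-2-en-1-yl)-2H-chromen-6-yl]-5-(methoxymethoxy)-8-(2-methylbut-3-en-2-yl)-4H-chromen-4-one | C=CC(C)(C)c1c(O)cc(OCOC)c2c(=O)c(O)c(-c3cc(O)c4c(c3CC=C(C)C)C=CC(C)(C)O4)oc12 | intermediate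
13 | Broussoflavonol D (achiral) | C=CC(C)(C)c1c(O)cc(O)c2c(=O)c(O)c(-c3cc(O)c4c(c3CC=C(C)C)C=CC(C)(C)O4)oc12 | target

**Step count and risks**

Total step count: 7. Longest linear sequence: 5 steps (steps 1, 2, 5, 6, 7, or equally 3, 4, 5, 6, 7).

Three steps most likely to fail:

Step 6 (the proposed new cascade). Likely failures are enolisation to a 2'-(1,1-dimethylallyl) isomer that does not relay, thermal loss of a prenyl group, and C6 instead of C8 attack on ring A. The fallback uses known chemistry: the ring B prenyl group is put on carbon by cross-coupling and only a single precedented Claisen rearrangement is left for the end. It sets out from ketone 4 and chloroalkyne 6 and comes back to the route at 12. Purchased 2-bromo-4,5-dihydroxybenzaldehyde F1 is etherified at its 4-OH with 6 (K2CO3, KI, CuI, DMF, 60 °C) to give 2-bromo-5-hydroxy-4-[(2-methylbut-3-yn-2-yl)oxy]benzaldehyde F2. Heating (PhNEt2, 150 °C) gives 5-bromo-8-hydroxy-2,2-dimethyl-2H-chromene-6-carbaldehyde F3 by the usual propargyl Claisen and oxa-6π sequence. Stille coupling with tributyl(3-methylbut-2-en-1-yl)stannane (Pd(PPh3)4, DMF, 90 °C) gives 8-hydroxy-2,2-dimethyl-5-(3-methylbut-2-en-1-yl)-2H-chromene-6-carbaldehyde F4. Claisen–Schmidt condensation of F4 with 4 (KOH, EtOH, rt) gives (E)-3-[8-hydroxy-2,2-dimethyl-5-(3-methylbut-2-en-1-yl)-2H-chromen-6-yl]-1-{2-hydroxy-6-(methoxymethoxy)-4-[(3-methylbut-2-en-1-yl)oxy]phenyl}prop-2-en-1-one F5. Algar–Flynn–Oyamada oxidation (H2O2, NaOH, MeOH, 0 °C) gives 3-hydroxy-2-[8-hydroxy-2,2-dimethyl-5-(3-methylbut-2-en-1-yl)-2H-chromen-6-yl]-5-(methoxymethoxy)-7-[(3-methylbut-2-en-1-yl)oxy]-4H-chromen-4-one F6. Heating F6 (PhNEt2, 195 °C) rearranges its 7-O-prenyl ether to the 8-(1,1-dimethylallyl) phenol 12, and step 7 follows unchanged.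

Step 5 (one-flask condensation and oxidative cyclisation). Likely failures are aurone formation from the 6'-alkoxychalcone and incomplete condensation. The fallback separates ring closure from C3 oxygenation; it sets out from chalcone 9, this time isolated after the KOH stage, and comes back at 10. NaOAc in refluxing EtOH closes 9 by oxa-Michael addition to racemic 5-(methoxymethoxy)-7-[(3-methylbut-2-en-1-yl)oxy]-2-{3-[(3-methylbut-2-en-1-yl)oxy]-4-[(2-methylbut-3-yn-2-yl)oxy]phenyl}-2,3-dihydro-4H-chromen-4-one F7. IBX in DMSO at 85 °C dehydrogenates it to 5-(methoxymethoxy)-7-[(3-methylbut-2-en-1-yl)oxy]-2-{3-[(3-methylbut-2-en-1-yl)oxy]-4-[(2-methylbut-3-yn-2-yl)oxy]phenyl}-4H-chromen-4-one F8. Lithiation at C3 with lithium diisopropylamide (LiN(iPr)2, THF, −78 °C, one extra equivalent for the alkyne C–H), borylation with B(OMe)3 and oxidation (H2O2, NaOH, 0 °C) then give flavonol 10.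

Step 3 (site-selective etherification of the catechol). Likely failures are a mixture of 3-O and 4-O ethers or a sluggish reaction of the tertiary chloride. The fallback reverses the order of the two alkylations and uses the dianion to fix the site; it sets out from 5 and comes back at 8. The dianion of 5 (NaH, 2.2 equiv, DMSO, rt) is alkylated with one equivalent of 2 at the more nucleophilic 3-oxide to give 4-hydroxy-3-[(3-methylbut-2-en-1-yl)oxy]benzaldehyde F9. Its single remaining phenol is then etherified with an excess of 6 (K2CO3, KI, CuI, DMF, 65 °C) to give 8.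

**Further compounds**
F1 | step 6 | 2-bromo-4,5-dihydroxybenzaldehyde (purchased) | O=Cc1cc(O)c(O)cc1Br
F2 | step 6 | 2-bromo-5-hydroxy-4-[(2-methylbut-3-yn-2-yl)oxy]benzaldehyde | O=Cc1cc(O)c(OC(C)(C)C#C)cc1Br
F3 | step 6 | 5-bromo-8-hydroxy-2,2-dimethyl-2H-chromene-6-carbaldehyde | O=Cc1cc(O)c2OC(C)(C)C=Cc2c1Br
F4 | step 6 | 8-hydroxy-2,2-dimethyl-5-(3-methylbut-2-en-1-yl)-2H-chromene-6-carbaldehyde | O=Cc1cc(O)c2OC(C)(C)C=Cc2c1CC=C(C)C
F5 | step 6 | (E)-3-[8-hydroxy-2,2-dimethyl-5-(3-methylbut-2-en-1-yl)-2H-chromen-6-yl]-1-{2-hydroxy-6-(methoxymethoxy)-4-[(3-methylbut-2-en-1-yl)oxy]phenyl}prop-2-en-1-one | O=C(/C=C/c1cc(O)c2OC(C)(C)C=Cc2c1CC=C(C)C)c1c(O)cc(OCC=C(C)C)cc1OCOC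
F6 | step 6 | 3-hydroxy-2-[8-hydroxy-2,2-dimethyl-5-(3-methylbut-2-en-1-yl)-2H-chromen-6-yl]-5-(methoxymethoxy)-7-[(3-methylbut-2-en-1-yl)oxy]-4H-chromen-4-one | COCOc1cc(OCC=C(C)C)cc2oc(-c3cc(O)c4OC(C)(C)C=Cc4c3CC=C(C)C)c(O)c(=O)c12
F7 | step 5 | racemic 5-(methoxymethoxy)-7-[(3-methylbut-2-en-1-yl)oxy]-2-{3-[(3-methylbut-2-en-1-yl)oxy]-4-[(2-methylbut-3-yn-2-yl)oxy]phenyl}-2,3-dihydro-4H-chromen-4-one | COCOc1cc(OCC=C(C)C)cc2OC(c3ccc(OC(C)(C)C#C)c(OCC=C(C)C)c3)CC(=O)c12
F8 | step 5 | 5-(methoxymethoxy)-7-[(3-methylbut-2-en-1-yl)oxy]-2-{3-[(3-methylbut-2-en-1-yl)oxy]-4-[(2-methylbut-3-yn-2-yl)oxy]phenyl}-4H-chromen-4-one | COCOc1cc(OCC=C(C)C)cc2oc(-c3ccc(OC(C)(C)C#C)c(OCC=C(C)C)c3)cc(=O)c12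
F9 | step 3 | 4-hydroxy-3-[(3-methylbut-2-en-1-yl)oxy]benzaldehyde | O=Cc1ccc(O)c(OCC=C(C)C)c1
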